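**Retrosynthetic overview**
1. Target 33 ⇐ silyl ether 32 ⇐ epoxy diol 24 + (Z)-acid 31: hydroxyl-directed opening of the 7α,8α-epoxide at C7 makes the C7–O ester bond with inversion and frees the 8α-OH.
2. 24 ⇐ enol triflate 22 (C4–C11 by Stille hydroxymethylation) ⇐ epoxy ketone 20 ⇐ cis-fused bicyclic ketone 18 (bromohydrin, then closure to the α-epoxide).
3. 18 ⇐ pyranone acetal ester 8 + alkenyl trifluoroborate 14: rhodium-catalysed conjugate alkenylation forms C8–C9, then enolate alkylation forms C5–C6.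
4. 8 ⇐ furfuryl alcohol 5 + acid 4 (from 1 + 2 by copper-catalysed conjugate addition); 14 ⇐ but-2-yne-1,4-diol 9; 31 ⇐ 4-bromophenol 25 + propiolic acid 29 (Stille coupling).
5. Ring order: pyran ring first (Achmatowicz), cyclopentene second (annulation on the enone); the epoxide is opened last.

Convention: iridoid numbering (C1 acetal carbon, O2, C3=C4, C5 and C9 ring fusion, C6, C7, C8; C10 on C8, C11 on C4); β is the face of H-5 and H-9; TBS = tert-butyldimethylsilyl.
Assumption: where a chiral ligand, catalyst or tartrate is named, the enantiomer meant is the one that gives the configuration drawn.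

**Route**

Step 1
Reactants: 1 methyl (E)-but-2-enoate; 2 ethylmagnesium bromide
Product: 3 methyl (R)-3-methylpentanoate
Conditions: CuI (1 mol %), (S)-Tol-BINAP (1.5 mol %), t-BuOMe, −40 °C
Reagents that add atoms: none
Why: Copper-catalysed asymmetric conjugate addition of a Grignard reagent to an enoate: the Tol-BINAP complex of monovalent copper delivers ethyl to one enantioface of the crotonate and thereby sets the (R) centre.

Step 2
Reactants: 3 methyl (R)-3-methylpentanoate
Product: 4 (R)-3-methylpentanoic acid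
Conditions: LiOH, THF/H2O, 25 °C; then 1 M HCl
Reagents that add atoms: lithium hydroxide, [Li+].[OH-]
Why: Saponification of the methyl ester; the stereocentre is β to the carbonyl group and cannot epimerise.

Step 3
Reactants: 5 furfuryl alcohol
Product: 6 racemic 6-hydroxy-2H-pyran-3(6H)-one
Conditions: NBS, NaHCO3, THF/H2O (4:1), 0 °C
Reagents that add atoms: water, O
Why: Achmatowicz oxidative ring expansion: bromonium-induced hydration of the furan gives the cis-enedione that closes to the pyranone lactol (racemic and configurationally labile at C1).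

Step 4
Reactants: 4 (R)-3-methylpentanoic acid; 6 racemic 6-hydroxy-2H-pyran-3(6H)-one
Product: 8 (S)-5-oxo-5,6-dihydro-2H-pyran-2-yl (R)-3-methylpentanoate, via mixed pivalic anhydride 7 (not isolated)
Conditions: 4, t-BuCOCl, i-Pr2NEt, CH2Cl2, 0 °C; then 6, (S)-benzotetramisole (5 mol %), −20 °C
Reagents that add atoms: none
Why: Acylative dynamic kinetic resolution by isothiourea (acyl-transfer) catalysis: the lactol enantiomers interconvert by ring opening while the chiral acyl-isothiouronium ion formed at the less hindered carbonyl of 7 acylates only one of them and so sets (S)-C1 as the acetal ester.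

Step 5
Reactants: 9 but-2-yne-1,4-diol
Product: 10 4-[(tert-butyldimethylsilyl)oxy]but-2-yn-1-ol
Conditions: TBSCl (0.3 equiv), imidazole, DMF, 0 °C
Reagents that add atoms: tert-butyldimethylsilyl chloride, CC(C)(C)[Si](C)(C)Cl
Why: Statistical monosilylation of a symmetrical diol used in threefold excess.

Step 6
Reactants: 10 4-[(tert-butyldimethylsilyl)oxy]but-2-yn-1-ol
Product: 12 (Z)-4-[(tert-butyldimethylsilyl)oxy]-3-iodobut-2-en-1-ol, via cyclic sodium alkenylaluminate 11 (not isolated)
Conditions: NaAlH2(OCH2CH2OMe)2, THF, 0 °C; then I2, −78 °C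
Reagents that add atoms: iodine, II
Why: Hydroxyl-directed trans-hydroalumination of the propargylic alcohol places aluminium on the carbon remote from the free hydroxyl group in a five-membered ring and iodinolysis with retention then fixes iodine cis to CH2OH (Z).

Step 7
Reactants: 12 (Z)-4-[(tert-butyldimethylsilyl)oxy]-3-iodobut-2-en-1-ol
Product: 14 potassium (E)-{1-[(tert-butyldimethylsilyl)oxy]-4-hydroxybut-2-en-2-yl}trifluoroborate, via pinacol boronate 13 (not isolated)
Conditions: B2pin2, PdCl2(PPh3)2 (3 mol %), PPh3, KOPh, toluene, 50 °C; then KHF2, MeOH/H2O, 25 °C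
Reagents that add atoms: bis(pinacolato)diboron, CC1(C)OB(OC1(C)C)B2OC(C)(C)C(C)(C)O2; potassium hydrogen difluoride, [K+].F[H-]F
Why: Miyaura borylation (oxidative addition to zerovalent palladium then transmetalation with the diboron reagent) replaces iodine by boron with retention of the alkene geometry and KHF2 converts the boronate into the open-chain trifluoroborate salt that cannot close to a cyclic boronic hemiester.

Step 8
Reactants: 8 (S)-5-oxo-5,6-dihydro-2H-pyran-2-yl (R)-3-methylpentanoate; 14 potassium (E)-{1-[(tert-butyldimethylsilyl)oxy]-4-hydroxybut-2-en-2-yl}trifluoroborate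
Product: 15 (2S,3S)-3-{(E)-1-[(tert-butyldimethylsilyl)oxy]-4-hydroxybut-2-en-2-yl}-5-oxotetrahydro-2H-pyran-2-yl (R)-3-methylpentanoate
Conditions: [Rh(OH)(cod)]2 (3 mol %), 1,4-dioxane/H2O (6:1), 40 °C
Reagents that add atoms: none
Why: Hayashi–Miyaura rhodium-catalysed 1,4-addition: transmetalation gives an alkenyl complex of monovalent rhodium that inserts the enone on the face anti to the pseudoaxial C1 acyloxy group (C8–C9 bond formed; H-9 β; alkene geometry retained) and water protonates the oxa-π-allyl rhodium so that the anomeric ester never meets a hard nucleophile.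

Step 9
Reactants: 15 (2S,3S)-3-{(E)-1-[(tert-butyldimethylsilyl)oxy]-4-hydroxybut-2-en-2-yl}-5-oxotetrahydro-2H-pyran-2-yl (R)-3-methylpentanoate
Product: 16 (2S,3S)-3-{(E)-4-bromo-1-[(tert-butyldimethylsilyl)oxy]but-2-en-2-yl}-5-oxotetrahydro-2H-pyran-2-yl (R)-3-methylpentanoate
Conditions: CBr4, PPh3, CH2Cl2, 0 °C
Reagents that add atoms: carbon tetrabromide, BrC(Br)(Br)Br
Why: Appel reaction converts the primary allylic alcohol into the bromide under neutral conditions that spare the acetal ester and the silyl ether.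

Step 10
Reactants: 16 (2S,3S)-3-{(E)-4-bromo-1-[(tert-butyldimethylsilyl)oxy]but-2-en-2-yl}-5-oxotetrahydro-2H-pyran-2-yl (R)-3-methylpentanoate
Product: 18 (1S,4aS,7aS)-7-{[(tert-butyldimethylsilyl)oxy]methyl}-4-oxo-1,3,4,4a,5,7a-hexahydrocyclopenta[c]pyran-1-yl (R)-3-methylpentanoate, via potassium enolate 17 (not isolated)
Conditions: KN(SiMe3)2 (0.95 equiv), THF, −78 to −20 °C
Reagents that add atoms: none
Why: Intramolecular SN2 C-alkylation of the ketone enolate by the cis-disposed allylic bromide (5-exo-tet cyclopentene annulation): the tether on C9 can reach only the same face of C5 which sets the cis ring fusion (H-5 β) while an enolate formed on the C3 side cannot cyclise and returns by proton exchange.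

Step 11
Reactants: 18 (1S,4aS,7aS)-7-{[(tert-butyldimethylsilyl)oxy]methyl}-4-oxo-1,3,4,4a,5,7a-hexahydrocyclopenta[c]pyran-1-yl (R)-3-methylpentanoate
Product: 19 (1S,4aS,6S,7R,7aS)-6-bromo-7-hydroxy-7-{[(tert-butyldimethylsilyl)oxy]methyl}-4-oxooctahydrocyclopenta[c]pyran-1-yl (R)-3-methylpentanoate
Conditions: NBS, THF/H2O (4:1), 0 °C, dark
Reagents that add atoms: N-bromosuccinimide, O=C1CCC(=O)N1Br; water, O
Why: Bromohydrin formation: the bromonium ion forms on the convex β face and water opens it at the tertiary C8 from the α face (Markovnikov and anti) which gives 7β-Br and 8α-OH with C10 pushed to the β face.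

Step 12
Reactants: 19 (1S,4aS,6S,7R,7aS)-6-bromo-7-hydroxy-7-{[(tert-butyldimethylsilyl)oxy]methyl}-4-oxooctahydrocyclopenta[c]pyran-1-yl (R)-3-methylpentanoate
Product: 20 7α,8α-epoxy ketone (epoxide of 18 on the face opposite H-5 and H-9)
Conditions: DBU, CH2Cl2, 25 °C
Reagents that add atoms: none
Why: Intramolecular Williamson etherification: the C8 alkoxide displaces the trans C7 bromide with inversion and gives the 7α,8α-epoxide (the face opposite to that of a direct peracid epoxidation).

Step 13
Reactants: 20 7α,8α-epoxy ketone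
Product: 22 C3=C4 enol triflate of 20 (OSO2CF3 on C4), via potassium enolate 21 (not isolated)
Conditions: KN(SiMe3)2, THF, −78 °C; then PhNTf2
Reagents that add atoms: N-phenylbis(trifluoromethanesulfonimide), O=S(=O)(N(c1ccccc1)S(=O)(=O)C(F)(F)F)C(F)(F)F
Why: Kinetic enolate formation and O-sulfonylation: the base removes a C3 proton because the ring-fusion C5–H is hindered and the enolate is trapped as the C3=C4 enol triflate.

Step 14
Reactants: 22 C3=C4 enol triflate
Product: 23 11-hydroxy enol ether (CH2OH on C4; epoxide and 10-O-TBS kept)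
Conditions: Bu3SnCH2OH, Pd(PPh3)4 (5 mol %), LiCl, 1,4-dioxane, 90 °C
Reagents that add atoms: (tributylstannyl)methanol, CCCC[Sn](CCCC)(CCCC)CO
Why: Stille cross-coupling (Kosugi-type hydroxymethylation): oxidative addition of the enol triflate to zerovalent palladium and LiCl-assisted transmetalation of the stannylmethanol install C11 at the alcohol oxidation level so that no hydride reagent has to meet the acetal ester.

Step 15
Reactants: 23 11-hydroxy enol ether
Product: 24 7α,8α-epoxy-10,11-diol
Conditions: Bu4NF, AcOH (1:1), THF, 0 °C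
Reagents that add atoms: none
Why: Fluoride-mediated desilylation buffered with AcOH which suppresses Payne rearrangement of the resulting 2,3-epoxy alcohol and cleavage of the acetal ester.

Step 16
Reactants: 25 4-bromophenol
Product: 26 (4-bromophenoxy)(tert-butyl)dimethylsilane
Conditions: TBSCl, imidazole, CH2Cl2, 25 °C
Reagents that add atoms: tert-butyldimethylsilyl chloride, CC(C)(C)[Si](C)(C)Cl
Why: Imidazole-assisted silylation of the phenol.

Step 17
Reactants: 26 (4-bromophenoxy)(tert-butyl)dimethylsilane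
Product: 28 tributyl{4-[(tert-butyldimethylsilyl)oxy]phenyl}stannane, via aryllithium 27 (not isolated)
Conditions: n-BuLi, THF, −78 °C; then Bu3SnCl
Reagents that add atoms: tributyltin chloride, CCCC[Sn](Cl)(CCCC)CCCC
Why: Bromine–lithium exchange followed by stannylation of the aryllithium.

Step 18
Reactants: 29 propiolic acid
Product: 30 (Z)-3-iodoacrylic acid
Conditions: NaI, AcOH, 70 °C
Reagents that add atoms: sodium iodide, [Na+].[I-]
Why: Anti hydroiodination of the ynoic acid by conjugate addition of iodide and protonation gives the kinetic (Z)-3-iodoacrylic acid.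

Step 19
Reactants: 28 tributyl{4-[(tert-butyldimethylsilyl)oxy]phenyl}stannane; 30 (Z)-3-iodoacrylic acid
Product: 31 (Z)-3-{4-[(tert-butyldimethylsilyl)oxy]phenyl}acrylic acid
Conditions: Pd2(dba)3 (2.5 mol %), AsPh3 (20 mol %), DMF, 25 °C, dark
Reagents that add atoms: none
Why: Stille cross-coupling at zerovalent palladium with the soft AsPh3 ligand proceeds with retention of the Z geometry of the iodoacrylate and tolerates the free acid and the aryl silyl ether.

Step 20
Reactants: 24 7α,8α-epoxy-10,11-diol; 31 (Z)-3-{4-[(tert-butyldimethylsilyl)oxy]phenyl}acrylic acid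
Product: 32 phenol O-TBS ether of the target
Conditions: Ph2BOCH2CH2NH2 (10 mol %), i-Pr2NEt (20 mol %), MeCN, 40 °C, dark
Reagents that add atoms: none
Why: Proposed new method: borinic acid-catalysed, hydroxyl-directed acyloxylative opening of a 2,3-epoxy alcohol, in which Ph2BOH (released from the aminoethyl ester) reversibly esterifies the C10 hydroxyl and, as a tethered Lewis acid, coordinates the epoxide oxygen in a five-membered chelate that polarises the distal C7–O bond, so that the ammonium carboxylate of 31 attacks the secondary C7 from the convex β face with inversion (7β-ester and 8α-OH; SN2 attack at the fully substituted C8 is disfavoured) and the product leaves as its 1,2-diol borinate, which is exchanged by fresh substrate and masks the diol against acyl migration; the closest known reaction types are the borinic acid-catalysed C3-selective opening of 2,3-epoxy alcohols by halide, amine and thiol nucleophiles and the stoichiometric Ti(OiPr)4-mediated C3 opening of 2,3-epoxy alcohols by carboxylic acids.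

Step 21
Reactants: 32 phenol O-TBS ether of the target
Product: 33 (1S,4aS,6S,7R,7aS)-7-hydroxy-4,7-bis(hydroxymethyl)-6-{[(2Z)-3-(4-hydroxyphenyl)prop-2-enoyl]oxy}-1,4a,5,6,7,7a-hexahydrocyclopenta[c]pyran-1-yl (3R)-3-methylpentanoate
Conditions: HF·pyridine, pyridine, THF, 0 °C, dark
Reagents that add atoms: none
Why: Buffered fluoride cleavage of the aryl silyl ether under conditions (pyridine buffer and darkness) that leave the acetal ester, the enol ether and the Z-cinnamate untouched.

**Compound list**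
1 | methyl (E)-but-2-enoate | C/C=C/C(=O)OC | starting material
2 | ethylmagnesium bromide | CC[Mg]Br | starting material
3 | methyl (R)-3-methylpentanoate | CC[C@@H](C)CC(=O)OC | intermediate
4 | (R)-3-methylpentanoic acid | CC[C@@H](C)CC(=O)O | intermediate
5 | furfuryl alcohol (furan-2-ylmethanol) | OCc1ccco1 | starting material
6 | racemic 6-hydroxy-2H-pyran-3(6H)-one | OC1OCC(=O)C=C1 | intermediate
7 | (R)-3-methylpentanoic pivalic anhydride | CC[C@@H](C)CC(=O)OC(=O)C(C)(C)C | intermediate
8 | (S)-5-oxo-5,6-dihydro-2H-pyran-2-yl (R)-3-methylpentanoate | CC[C@@H](C)CC(=O)O[C@@H]1OCC(=O)C=C1 | intermediate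
9 | but-2-yne-1,4-diol | OCC#CCO | starting material
10 | 4-[(TBS)oxy]but-2-yn-1-ol | OCC#CCO[Si](C)(C)C(C)(C)C | intermediate
11 | cyclic sodium alkenylaluminate (five-membered O–Al–C=C ring, Al on the carbon bearing CH2OTBS, two 2-methoxyethoxy ligands) | COCCO[Al-]1(OCCOC)OCC=C1CO[Si](C)(C)C(C)(C)C.[Na+] | intermediate
12 | (Z)-4-[(TBS)oxy]-3-iodobut-2-en-1-ol (I cis to CH2OH) | OC/C=C(\I)CO[Si](C)(C)C(C)(C)C | intermediate
13 | (E)-4-[(TBS)oxy]-3-(4,4,5,5-tetramethyl-1,3,2-dioxaborolan-2-yl)but-2-en-1-ol (B cis to CH2OH) | OC/C=C(\B1OC(C)(C)C(C)(C)O1)CO[Si](C)(C)C(C)(C)C | intermediate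
14 | potassium (E)-{1-[(TBS)oxy]-4-hydroxybut-2-en-2-yl}trifluoroborate (B cis to CH2OH) | OC/C=C(\[B-](F)(F)F)CO[Si](C)(C)C(C)(C)C.[K+] | intermediate
15 | (2S,3S)-3-{(E)-1-[(TBS)oxy]-4-hydroxybut-2-en-2-yl}-5-oxotetrahydro-2H-pyran-2-yl (R)-3-methylpentanoate (side chain trans to the acyloxy group; CH2OH cis to the ring carbon) | CC[C@@H](C)CC(=O)O[C@@H]1OCC(=O)C[C@H]1/C(CO[Si](C)(C)C(C)(C)C)=C\CO | intermediate
16 | (2S,3S)-3-{(E)-4-bromo-1-[(TBS)oxy]but-2-en-2-yl}-5-oxotetrahydro-2H-pyran-2-yl (R)-3-methylpentanoate | CC[C@@H](C)CC(=O)O[C@@H]1OCC(=O)C[C@H]1/C(CO[Si](C)(C)C(C)(C)C)=C\CBr | intermediate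
17 | potassium enolate of 16 (C4–O−, C4=C5) | CC[C@@H](C)CC(=O)O[C@@H]1OCC([O-])=C[C@H]1/C(CO[Si](C)(C)C(C)(C)C)=C\CBr.[K+] | intermediate
18 | (1S,4aS,7aS)-7-{[(TBS)oxy]methyl}-4-oxo-1,3,4,4a,5,7a-hexahydrocyclopenta[c]pyran-1-yl (R)-3-methylpentanoate (cis-fused, H-5β, H-9β, 1β-acyloxy, C7=C8) | CC[C@@H](C)CC(=O)O[C@@H]1OCC(=O)[C@H]2CC=C(CO[Si](C)(C)C(C)(C)C)[C@@H]12 | intermediate
19 | (1S,4aS,6S,7R,7aS)-6-bromo-7-hydroxy-7-{[(TBS)oxy]methyl}-4-oxooctahydrocyclopenta[c]pyran-1-yl (R)-3-methylpentanoate (7β-Br, 8α-OH, 8β-CH2OTBS) | CC[C@@H](C)CC(=O)O[C@@H]1OCC(=O)[C@H]2C[C@H](Br)[C@](O)(CO[Si](C)(C)C(C)(C)C)[C@@H]12 | intermediate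
20 | 7α,8α-epoxy ketone: 18 with the C7=C8 bond replaced by an epoxide whose oxygen lies on the α face (C10H2OTBS β, C4 ketone, C3H2) | CC[C@@H](C)CC(=O)O[C@@H]1OCC(=O)[C@H]2C[C@H]3O[C@@]3(CO[Si](C)(C)C(C)(C)C)[C@@H]12 | intermediate
21 | potassium enolate of 20 (C4–O−, C3=C4) | CC[C@@H](C)CC(=O)O[C@@H]1OC=C([O-])[C@H]2C[C@H]3O[C@@]3(CO[Si](C)(C)C(C)(C)C)[C@@H]12.[K+] | intermediate
22 | enol triflate: C3=C4 with OSO2CF3 on C4, 7α,8α-epoxide, 10-O-TBS, 1β-[(R)-3-methylpentanoyl]oxy | CC[C@@H](C)CC(=O)O[C@@H]1OC=C(OS(=O)(=O)C(F)(F)F)[C@H]2C[C@H]3O[C@@]3(CO[Si](C)(C)C(C)(C)C)[C@@H]12 | intermediate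
23 | 11-hydroxy enol ether: as 22 with CH2OH on C4 in place of the triflate | CC[C@@H](C)CC(=O)O[C@@H]1OC=C(CO)[C@H]2C[C@H]3O[C@@]3(CO[Si](C)(C)C(C)(C)C)[C@@H]12 | intermediate
24 | 7α,8α-epoxy-10,11-diol: as 23 with free C10 hydroxyl | CC[C@@H](C)CC(=O)O[C@@H]1OC=C(CO)[C@H]2C[C@H]3O[C@@]3(CO)[C@@H]12 | intermediate
25 | 4-bromophenol | Oc1ccc(Br)cc1 | starting material
26 | (4-bromophenoxy)(tert-butyl)dimethylsilane | CC(C)(C)[Si](C)(C)Oc1ccc(Br)cc1 | intermediate
27 | {4-[(TBS)oxy]phenyl}lithium | [Li]c1ccc(O[Si](C)(C)C(C)(C)C)cc1 | intermediate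
28 | tributyl{4-[(TBS)oxy]phenyl}stannane | CCCC[Sn](CCCC)(CCCC)c1ccc(O[Si](C)(C)C(C)(C)C)cc1 | intermediate
29 | propiolic acid (prop-2-ynoic acid) | C#CC(=O)O | starting material
30 | (Z)-3-iodoacrylic acid | OC(=O)/C=C\I | intermediate
31 | (Z)-3-{4-[(TBS)oxy]phenyl}acrylic acid | OC(=O)/C=C\c1ccc(O[Si](C)(C)C(C)(C)C)cc1 | intermediate
32 | (1S,4aS,6S,7R,7aS)-7-hydroxy-4,7-bis(hydroxymethyl)-6-{[(2Z)-3-{4-[(TBS)oxy]phenyl}prop-2-enoyl]oxy}-1,4a,5,6,7,7a-hexahydrocyclopenta[c]pyran-1-yl (3R)-3-methylpentanoate | CC[C@@H](C)CC(=O)O[C@@H]1OC=C(CO)[C@H]2C[C@H](OC(=O)/C=C\c3ccc(O[Si](C)(C)C(C)(C)C)cc3)[C@](O)(CO)[C@@H]12 | intermediate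
33 | (1S,4aS,6S,7R,7aS)-7-hydroxy-4,7-bis(hydroxymethyl)-6-{[(2Z)-3-(4-hydroxyphenyl)prop-2-enoyl]oxy}-1,4a,5,6,7,7a-hexahydrocyclopenta[c]pyran-1-yl (3R)-3-methylpentanoate | CC[C@@H](C)CC(=O)O[C@@H]1OC=C(CO)[C@H]2C[C@H](OC(=O)/C=C\c3ccc(O)cc3)[C@](O)(CO)[C@@H]12 | target

**Totals**
Total step count: 21.
Longest linear sequence: 13 steps (steps 5, 6, 7, 8, 9, 10, 11, 12, 13, 14, 15, 20, 21 from diol 9; equally steps 1, 2, 4 and then 8 to 15, 20, 21 from ester 1).

**Steps most likely to fail**

1. Step 20 (the proposed new method). The carboxylate may be too weak a nucleophile for the neopentyl-type C7, or the acyl group may migrate to O-10. The fallback uses known chemistry and builds the cinnamate on the scaffold instead of delivering it whole. It sets out from 24: a stoichiometric Ti(OiPr)4-mediated C3-selective opening of the 2,3-epoxy alcohol with the small acid 30 (CH2Cl2, 25 °C) gives the 7β-O-[(Z)-3-iodoacryloyl] 8α,10,11-triol F1. A neutral Stille coupling of F1 with stannane 28 (Pd2(dba)3, AsPh3, DMF, 25 °C, dark) then forms the aryl–alkene bond with retention of the Z geometry and comes back to the route at 32.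

2. Step 11 (with its partner step 12). The plan needs the bromonium ion on the β face and water entering C8 from the more hindered α face; if the facial or regiochemical outcome is poor, the α-epoxide is made by reagent control instead. The fallback sets out from 18: Bu4NF/AcOH in THF removes the silyl group to give the allylic alcohol F2. Sharpless asymmetric epoxidation (Ti(OiPr)4, diethyl tartrate, t-BuOOH, 4 Å sieves, CH2Cl2, −20 °C), with the tartrate chosen to deliver oxygen to the α face, gives the 7α,8α-epoxy alcohol F3. Resilylation with TBSCl and imidazole comes back to the route at 20.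

3. Step 4. The chiral acyl-isothiouronium ion derived from a β-branched mixed anhydride may give only moderate selectivity between the lactol enantiomers. The fallback separates the stereo-determining event from the introduction of the chiral acid. It sets out from 6: the same acyl-transfer dynamic kinetic resolution run with the simple reagent Boc2O gives the (S)-tert-butyl carbonate F4. A stereoretentive allylic substitution at zerovalent palladium (Pd2(dba)3, PPh3, CH2Cl2, 0 °C; ionisation and carboxylate capture each occur with inversion) with acid 4 as the nucleophile comes back to the route at 8.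

**Further compounds**
F1 | step 20 | (1S,4aS,6S,7R,7aS)-7-hydroxy-4,7-bis(hydroxymethyl)-6-{[(Z)-3-iodoprop-2-enoyl]oxy}-1,4a,5,6,7,7a-hexahydrocyclopenta[c]pyran-1-yl (R)-3-methylpentanoate | CC[C@@H](C)CC(=O)O[C@@H]1OC=C(CO)[C@H]2C[C@H](OC(=O)/C=C\I)[C@](O)(CO)[C@@H]12
F2 | step 11 | (1S,4aS,7aS)-7-(hydroxymethyl)-4-oxo-1,3,4,4a,5,7a-hexahydrocyclopenta[c]pyran-1-yl (R)-3-methylpentanoate | CC[C@@H](C)CC(=O)O[C@@H]1OCC(=O)[C@H]2CC=C(CO)[C@@H]12
F3 | step 11 | 7α,8α-epoxy alcohol: 20 with free C10 hydroxyl | CC[C@@H](C)CC(=O)O[C@@H]1OCC(=O)[C@H]2C[C@H]3O[C@@]3(CO)[C@@H]12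
F4 | step 4 | (S)-tert-butyl (5-oxo-5,6-dihydro-2H-pyran-2-yl) carbonate | CC(C)(C)OC(=O)O[C@@H]1OCC(=O)C=C1
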